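**Retrosynthetic overview**
1. The target is a 2-arylbenzofuran (ring A benzene, ring B furan) joined at its C2 to C5 of a 7-hydroxy-2,2-dimethylchroman (ring C benzene, ring D dimethylpyran); the last step removes two methoxymethyl ethers.
2. Ring B and the 1,1-dimethylallyl group at C7 of the benzofuran are made together from a diaryl alkyne whose ring A carries an O-prenyl group next to the alkyne: Claisen rearrangement, then 5-endo-dig closure of the freed phenol. The alkyne comes from a Sonogashira union of a ring A arylacetylene (from 2,4,6-trihydroxybenzaldehyde) with a 5-bromochromanol.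
3. Ring D is made first, in the key step: acetone is annulated onto a 2-bromo-6-fluoro-4-alkoxyacetophenone by aldol addition (C3–C2 bond) and intramolecular SNAr (O1–C8a bond) in one flask. The C4 ketone is then removed by ionic hydrogenation.
4. Enabling feature: in ring D the unit O1–C2(CH3)2 is acetone itself, and C8a (ring C) is ortho to C4a, which carries the C4–C3 chain. A temporary carbonyl at C4 therefore makes C3 an enolate carbon and at the same time activates a C8a–F bond for displacement by the acetone oxygen.
5. Order of ring formation: ring D (step 3), then ring B (step 9); rings A and C are bought as benzene derivatives.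

Key step: step 3

Remark: the target has no stereocentre, so no stereocontrol is needed; the locants O1, C2, C3, C4, C4a and C8a used here are those of the chroman ring system.

**Route**

Step 1
Reactants: 1 3-bromo-5-fluorophenol; 2 4-methoxybenzyl chloride
Product: 3 1-bromo-3-fluoro-5-[(4-methoxybenzyl)oxy]benzene
Conditions: K2CO3, DMF, 25 °C
Reagents that add atoms: 4-methoxybenzyl chloride (compound 2), COc1ccc(CCl)cc1
Why: Williamson ether synthesis (SN2 of the phenoxide on the benzylic chloride) should give an ether that withstands the two strongly basic steps that follow and is shed by the acid of step 4.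

Step 2
Reactants: 3 1-bromo-3-fluoro-5-[(4-methoxybenzyl)oxy]benzene; 4 N-methoxy-N-methylacetamide
Product: 7 1-{2-bromo-6-fluoro-4-[(4-methoxybenzyl)oxy]phenyl}ethan-1-one, via aryllithium 5 (not isolated), via tetrahedral adduct 6 (not isolated)
Conditions: LiN(iPr)2, THF, −78 °C; then MeC(O)N(OMe)Me, −78 to −40 °C
Reagents that add atoms: N-methoxy-N-methylacetamide (compound 4), CC(=O)N(C)OC
Why: Deprotonation should take the most acidic ring proton, the one flanked by fluorine and bromine (as with 1-bromo-3-fluorobenzene), and the aryllithium is acylated only once because the chelated tetrahedral adduct survives until work-up (Weinreb ketone synthesis).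

Step 3
Reactants: 7 1-{2-bromo-6-fluoro-4-[(4-methoxybenzyl)oxy]phenyl}ethan-1-one; 8 acetone
Product: 11 5-bromo-7-[(4-methoxybenzyl)oxy]-2,2-dimethyl-2,3-dihydro-4H-chromen-4-one, via lithium enolate 9 (not isolated), via lithium aldolate 10 (not isolated)
Conditions: LiN(SiMe3)2, THF, −78 °C; acetone (3 equiv), −78 °C; then DMPU, −78 to 50 °C
Reagents that add atoms: acetone (compound 8), CC(C)=O
Why: LiN(SiMe3)2 removes a proton from the acetyl CH3 of 7 to give enolate 9, whose carbon (the future C3) adds to the carbonyl carbon of acetone (the future C2) to give the tertiary lithium alkoxide 10; on warming with DMPU this alkoxide oxygen attacks the fluorine-bearing ring carbon (the future C8a), which lies ortho to the ketone, and fluoride leaves from the anionic σ-adduct (addition–elimination, SNAr). The closest known reaction types are the aldol addition of aryl methyl ketone enolates to ketones and the intramolecular SNAr of β-oxido ketones onto 2-fluoroaryl ketones that gives chroman-4-ones, here run in one flask. Ring D closes in a 6-exo-trig mode at C8a, helped by the gem-dimethyl group on the attacking oxygen-bearing carbon, and the negative charge of the σ-adduct is taken up by the C4 carbonyl. No stereocentre is formed. The step needs chemoselectivity between the two ortho leaving groups, which the far higher SNAr reactivity of C–F over C–Br should secure. It also needs ring closure to outrun retro-aldol and dehydration: retro-aldol is a reversible leak that the excess acetone refills, the SNAr is irreversible (LiF), and a single equivalent of base keeps the E1cB dehydration slow.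

Step 4
Reactants: 11 5-bromo-7-[(4-methoxybenzyl)oxy]-2,2-dimethyl-2,3-dihydro-4H-chromen-4-one
Product: 13 5-bromo-2,2-dimethyl-3,4-dihydro-2H-chromen-7-ol, via hydroxychromanone 12 (not isolated)
Conditions: Et3SiH, CF3CO2H, CH2Cl2, 0 to 40 °C
Reagents that add atoms: none
Why: Ionic hydrogenation: the acid first ionizes the 4-methoxybenzyl ether (its cation is reduced by the silane to 4-methylanisole), then the protonated, oxygen-stabilized aryl ketone takes up hydride twice from Et3SiH by way of the benzylic cation, which removes the temporary C4 carbonyl while the aryl bromide and the tertiary aryl ether should stay intact.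

Step 5
Reactants: 14 2,4,6-trihydroxybenzaldehyde; 15 chloromethyl methyl ether
Product: 16 2-hydroxy-4,6-bis(methoxymethoxy)benzaldehyde
Conditions: MOMCl (2.1 equiv), K2CO3, acetone, 0 to 25 °C
Reagents that add atoms: chloromethyl methyl ether (compound 15), COCCl
Why: O-Alkylation takes the two more reactive phenols, while the hydroxyl that is hydrogen-bonded to the aldehyde oxygen is the least nucleophilic and should stay free, as is usual for 2-hydroxyaryl carbonyl compounds.

Step 6
Reactants: 16 2-hydroxy-4,6-bis(methoxymethoxy)benzaldehyde; 17 1-bromo-3-methylbut-2-ene (prenyl bromide)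
Product: 18 2,4-bis(methoxymethoxy)-6-[(3-methylbut-2-en-1-yl)oxy]benzaldehyde
Conditions: K2CO3, DMF, 50 °C
Reagents that add atoms: 1-bromo-3-methylbut-2-ene (compound 17), CC(C)=CCBr
Why: Williamson ether synthesis (SN2 at the primary allylic carbon) on the remaining phenol places the prenyl group on the oxygen that will become the furan oxygen.

Step 7
Reactants: 18 2,4-bis(methoxymethoxy)-6-[(3-methylbut-2-en-1-yl)oxy]benzaldehyde; 19 dimethyl (1-diazo-2-oxopropyl)phosphonate (Ohira–Bestmann reagent)
Product: 20 2-ethynyl-1,5-bis(methoxymethoxy)-3-[(3-methylbut-2-en-1-yl)oxy]benzene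
Conditions: K2CO3, MeOH, THF, 25 °C
Reagents that add atoms: dimethyl (1-diazo-2-oxopropyl)phosphonate (compound 19), CC(=O)C(=[N+]=[N-])P(=O)(OC)OC
Why: Seyferth–Gilbert homologation with the Ohira–Bestmann reagent should turn the aldehyde carbon and one reagent carbon into a terminal alkyne under mild base that leaves the acetals and the prenyl ether untouched.

Step 8
Reactants: 13 5-bromo-2,2-dimethyl-3,4-dihydro-2H-chromen-7-ol; 20 2-ethynyl-1,5-bis(methoxymethoxy)-3-[(3-methylbut-2-en-1-yl)oxy]benzene
Product: 21 5-({2,4-bis(methoxymethoxy)-6-[(3-methylbut-2-en-1-yl)oxy]phenyl}ethynyl)-2,2-dimethyl-3,4-dihydro-2H-chromen-7-ol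
Conditions: PdCl2(MeCN)2 (3 mol%), XPhos (9 mol%), Cs2CO3, MeCN, 80 °C
Reagents that add atoms: none
Why: Copper-free Sonogashira coupling: the C5–Br bond, meta to both ring oxygens and so not deactivated, should add to zerovalent palladium bearing the bulky biarylphosphine much faster than the prenyl ether can ionize, and alkynyl transfer with reductive elimination forms the aryl–alkyne bond without protection of the phenol.

Step 9
Reactants: 21 5-({2,4-bis(methoxymethoxy)-6-[(3-methylbut-2-en-1-yl)oxy]phenyl}ethynyl)-2,2-dimethyl-3,4-dihydro-2H-chromen-7-ol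
Product: 23 5-[4,6-bis(methoxymethoxy)-7-(2-methylbut-3-en-2-yl)-1-benzofuran-2-yl]-2,2-dimethyl-3,4-dihydro-2H-chromen-7-ol, via alkynylphenol 22 (not isolated)
Conditions: Cs2CO3 (0.3 equiv), NMP, 180 °C
Reagents that add atoms: none
Why: Aromatic Claisen rearrangement ([3,3] shift) of the aryl prenyl ether carries the allyl unit with inversion to the only free ortho carbon (the other ortho position bears the alkyne), which creates the 1,1-dimethylallyl group and the free phenol of 22, whose phenoxide then adds 5-endo-dig to the neighbouring alkyne to close ring B, a capture that also removes the ortho-hydroxyl through which 1,1-dimethylallylphenols rearrange further on heating.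

Step 10
Reactants: 23 5-[4,6-bis(methoxymethoxy)-7-(2-methylbut-3-en-2-yl)-1-benzofuran-2-yl]-2,2-dimethyl-3,4-dihydro-2H-chromen-7-ol
Product: 24 2-(7-hydroxy-2,2-dimethyl-3,4-dihydro-2H-chromen-5-yl)-7-(2-methylbut-3-en-2-yl)-1-benzofuran-4,6-diol
Conditions: HCl (aq., 3 M), MeOH, 40 °C
Reagents that add atoms: none
Why: Acid-catalysed acetal exchange with methanol releases both phenols, and because acetal cleavage is much faster than protonation of the monosubstituted alkene, the ortho-hydroxy 1,1-dimethylallyl unit and the benzofuran should survive the brief, mild treatment.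

**Compound list**
1 | 3-bromo-5-fluorophenol | Oc1cc(F)cc(Br)c1 | starting material
2 | 4-methoxybenzyl chloride | COc1ccc(CCl)cc1 | starting material
3 | 1-bromo-3-fluoro-5-[(4-methoxybenzyl)oxy]benzene | COc1ccc(COc2cc(F)cc(Br)c2)cc1 | intermediate
4 | N-methoxy-N-methylacetamide | CC(=O)N(C)OC | starting material
5 | {2-bromo-6-fluoro-4-[(4-methoxybenzyl)oxy]phenyl}lithium | [Li]c1c(F)cc(OCc2ccc(OC)cc2)cc1Br | intermediate (not isolated)
6 | lithium 1-{2-bromo-6-fluoro-4-[(4-methoxybenzyl)oxy]phenyl}-1-[methoxy(methyl)amino]ethan-1-olate (racemic tetrahedral adduct) | CC(O[Li])(N(C)OC)c1c(F)cc(OCc2ccc(OC)cc2)cc1Br | intermediate (not isolated)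
7 | 1-{2-bromo-6-fluoro-4-[(4-methoxybenzyl)oxy]phenyl}ethan-1-one | CC(=O)c1c(F)cc(OCc2ccc(OC)cc2)cc1Br | intermediate
8 | acetone | CC(C)=O | starting material
9 | lithium 1-{2-bromo-6-fluoro-4-[(4-methoxybenzyl)oxy]phenyl}ethen-1-olate (enolate of 7) | C=C(O[Li])c1c(F)cc(OCc2ccc(OC)cc2)cc1Br | intermediate (not isolated)
10 | lithium 4-{2-bromo-6-fluoro-4-[(4-methoxybenzyl)oxy]phenyl}-2-methyl-4-oxobutan-2-olate (aldolate) | CC(C)(O[Li])CC(=O)c1c(F)cc(OCc2ccc(OC)cc2)cc1Br | intermediate (not isolated)
11 | 5-bromo-7-[(4-methoxybenzyl)oxy]-2,2-dimethyl-2,3-dihydro-4H-chromen-4-one | CC1(C)CC(=O)c2c(Br)cc(OCc3ccc(OC)cc3)cc2O1 | intermediate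
12 | 5-bromo-7-hydroxy-2,2-dimethyl-2,3-dihydro-4H-chromen-4-one | CC1(C)CC(=O)c2c(Br)cc(O)cc2O1 | intermediate (not isolated)
13 | 5-bromo-2,2-dimethyl-3,4-dihydro-2H-chromen-7-ol | CC1(C)CCc2c(Br)cc(O)cc2O1 | intermediate
14 | 2,4,6-trihydroxybenzaldehyde | O=Cc1c(O)cc(O)cc1O | starting material
15 | chloromethyl methyl ether | COCCl | starting material
16 | 2-hydroxy-4,6-bis(methoxymethoxy)benzaldehyde | COCOc1cc(O)c(C=O)c(OCOC)c1 | intermediate
17 | 1-bromo-3-methylbut-2-ene (prenyl bromide) | CC(C)=CCBr | starting material
18 | 2,4-bis(methoxymethoxy)-6-[(3-methylbut-2-en-1-yl)oxy]benzaldehyde | COCOc1cc(OCC=C(C)C)c(C=O)c(OCOC)c1 | intermediate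
19 | dimethyl (1-diazo-2-oxopropyl)phosphonate | CC(=O)C(=[N+]=[N-])P(=O)(OC)OC | starting material
20 | 2-ethynyl-1,5-bis(methoxymethoxy)-3-[(3-methylbut-2-en-1-yl)oxy]benzene | COCOc1cc(OCC=C(C)C)c(C#C)c(OCOC)c1 | intermediate
21 | 5-({2,4-bis(methoxymethoxy)-6-[(3-methylbut-2-en-1-yl)oxy]phenyl}ethynyl)-2,2-dimethyl-3,4-dihydro-2H-chromen-7-ol | COCOc1cc(OCC=C(C)C)c(C#Cc2cc(O)cc3OC(C)(C)CCc23)c(OCOC)c1 | intermediate
22 | 5-{[2-hydroxy-4,6-bis(methoxymethoxy)-3-(2-methylbut-3-en-2-yl)phenyl]ethynyl}-2,2-dimethyl-3,4-dihydro-2H-chromen-7-ol | C=CC(C)(C)c1c(O)c(C#Cc2cc(O)cc3OC(C)(C)CCc23)c(OCOC)cc1OCOC | intermediate (not isolated)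
23 | 5-[4,6-bis(methoxymethoxy)-7-(2-methylbut-3-en-2-yl)-1-benzofuran-2-yl]-2,2-dimethyl-3,4-dihydro-2H-chromen-7-ol | C=CC(C)(C)c1c(OCOC)cc(OCOC)c2cc(-c3cc(O)cc4OC(C)(C)CCc34)oc12 | intermediate
24 | 2-(7-hydroxy-2,2-dimethyl-3,4-dihydro-2H-chromen-5-yl)-7-(2-methylbut-3-en-2-yl)-1-benzofuran-4,6-diol | C=CC(C)(C)c1c(O)cc(O)c2cc(-c3cc(O)cc4c3CCC(C)(C)O4)oc12 | target

**Step count and risks**
Total step count: 10. Longest linear sequence: 7 steps (steps 1, 2, 3, 4, 8, 9, 10).

Steps most likely to fail:

1. Step 3. The lithium aldolate may revert to enolate and acetone, or dehydrate to the enone, faster than its oxygen closes onto the C–F carbon, and the twist of the doubly ortho-substituted aryl ketone out of the ring plane may slow the SNAr. The fallback sets out from 7 and comes back at 11. Hydroxide (KOH, DMSO/H2O, 80 °C) displaces the ketone-activated fluoride to give 1-{2-bromo-6-hydroxy-4-[(4-methoxybenzyl)oxy]phenyl}ethan-1-one F1. A Kabbe condensation of this 2-hydroxyacetophenone with acetone (pyrrolidine, MeOH, 60 °C; enamine aldol, dehydration, oxa-Michael ring closure) then gives 11.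

2. Step 9. At the temperature needed for the [3,3] shift the prenyl ether may instead fragment with loss of the prenyl group, or the allyl unit may move on to the para position by a second sigmatropic shift before the phenol is captured. The fallback sets out from 18 and comes back at 23. The Claisen rearrangement is run at the aldehyde stage under Lewis acid catalysis (Eu(fod)3, CHCl3, 60 °C; chelation between aldehyde oxygen and ether oxygen) to give 2-hydroxy-4,6-bis(methoxymethoxy)-3-(2-methylbut-3-en-2-yl)benzaldehyde F2. Homologation with 19 (K2CO3, MeOH) gives 2-ethynyl-3,5-bis(methoxymethoxy)-6-(2-methylbut-3-en-2-yl)phenol F3. Coupling of this 2-ethynylphenol with 13 (Pd(PPh3)2Cl2, CuI, Et3N, DMF, 70 °C) should pass through 22, which cyclizes in the flask to 23.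

3. Step 2. Acyl transfer from the amide to the hindered aryllithium may be slow enough that the aryllithium loses LiBr to an aryne or is quenched by proton transfer from the amide. The fallback sets out from 3 and comes back at 7. Aryllithium 5 is trapped at −78 °C with the much faster electrophile DMF to give 2-bromo-6-fluoro-4-[(4-methoxybenzyl)oxy]benzaldehyde F4. MeMgBr (THF, 0 °C) adds to give racemic 1-{2-bromo-6-fluoro-4-[(4-methoxybenzyl)oxy]phenyl}ethan-1-ol F5, and oxidation with Dess–Martin periodinane (CH2Cl2, 25 °C) gives 7.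

Further compounds
F1 | step 3 | 1-{2-bromo-6-hydroxy-4-[(4-methoxybenzyl)oxy]phenyl}ethan-1-one | CC(=O)c1c(O)cc(OCc2ccc(OC)cc2)cc1Br
F2 | step 9 | 2-hydroxy-4,6-bis(methoxymethoxy)-3-(2-methylbut-3-en-2-yl)benzaldehyde | C=CC(C)(C)c1c(O)c(C=O)c(OCOC)cc1OCOC
F3 | step 9 | 2-ethynyl-3,5-bis(methoxymethoxy)-6-(2-methylbut-3-en-2-yl)phenol | C=CC(C)(C)c1c(O)c(C#C)c(OCOC)cc1OCOC
F4 | step 2 | 2-bromo-6-fluoro-4-[(4-methoxybenzyl)oxy]benzaldehyde | O=Cc1c(F)cc(OCc2ccc(OC)cc2)cc1Br
F5 | step 2 | 1-{2-bromo-6-fluoro-4-[(4-methoxybenzyl)oxy]phenyl}ethan-1-ol (racemic) | CC(O)c1c(F)cc(OCc2ccc(OC)cc2)cc1Br
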